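Chromene numbering is used (O1, C2, C3, C4, C4a, C5, C6, C7, C8, C8a). Everything rests on the C5–C6 bond of the carbocycle: within the enolised β-triketone C4(=O)–C4a=C5(OH)–C6–C7(=O), C5 is an acyl carbon and C6 the α-carbon of the C7 ketone. A Dieckmann condensation closes that ring in one operation from a preformed cis-2,3-dimethyl-dihydropyranone that carries the ester (future C5) next to a quaternary carbon (future C8) bearing prenyl, lavandulyl and acetyl (future C7/C6). O1–C8a and the C8 configuration, set by a Fráter–Seebach prenylation, exist before closure, so fusion regiochemistry and the quaternary centre are not at stake. The phenylpropanoic acid arm is then added at C6.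

Key step: step 11

Remark on the chemistry: the target is one enol tautomer of a vinylogous triketone; all such tautomers are treated as one compound.
Remark on the chemistry: (R)-lavandulol (1) and (4S)-4-benzyl-3-propanoyl-1,3-thiazolidine-2-thione (10) are taken as purchasable.
Abbreviations: prenyl = 3-methylbut-2-en-1-yl; Lav = (2S)-5-methyl-2-(prop-1-en-2-yl)hex-4-en-1-yl, the lavandulyl group. Its centre is R in 1 and 2 only because CH2O or CH2I outranks isopropenyl.

Step 1
Reactants: 1 (R)-lavandulol
Product: 2 (R)-lavandulyl iodide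
Conditions: I2, PPh3, imidazole, CH2Cl2, 0 to 25 °C
Reagents that add atoms: iodine, II
Why: Appel-type (Garegg–Samuelsson) iodination of a primary alcohol by SN2 at CH2, which leaves the adjacent stereocentre untouched.

Step 2
Reactants: 3 methyl acetoacetate; 2 (R)-lavandulyl iodide
Product: 4 methyl 2-Lav-3-oxobutanoate (both C2 epimers)
Conditions: NaH, THF, 0 °C; then 2, DMF, 50 °C
Reagents that add atoms: none
Why: Acetoacetic ester C-alkylation with a soft, weakly basic enolate, chosen so that SN2 at the β-branched primary iodide outruns E2; the new C2 centre is uncontrolled and is made planar again in step 4.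

Step 3
Reactants: 4 methyl 2-Lav-3-oxobutanoate
Product: 5 methyl (3S)-3-hydroxy-2-Lav-butanoate (both C2 epimers)
Conditions: Ru2Cl4[(S)-BINAP]2·NEt3 (1 mol %), H2 (4 atm), MeOH, 50 °C
Reagents that add atoms: none
Why: Noyori asymmetric hydrogenation of a β-keto ester, in which the (S)-BINAP ruthenium chloride catalyst gives the (3S)-carbinol (the sense known for acetoacetates) and, under these low-pressure halide conditions, should leave the unfunctionalised olefins alone.

Step 4
Reactants: 5 methyl (3S)-3-hydroxy-2-Lav-butanoate; 6 prenyl bromide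
Product: 7 methyl (2R,3S)-3-hydroxy-2-Lav-2-prenylbutanoate
Conditions: lithium diisopropylamide (2.3 equiv), THF, −78 to −10 °C; then 6, −78 to −20 °C
Reagents that add atoms: none
Why: Fráter–Seebach alkylation, in which the dilithio alkoxide–enolate is a six-membered chelate of fixed geometry and prenyl bromide attacks the face anti to the C3 methyl group, so the (3S)-carbinol sets the quaternary centre (future C8) in the required sense from either C2 epimer.

Step 5
Reactants: 7 methyl (2R,3S)-3-hydroxy-2-Lav-2-prenylbutanoate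
Product: 8 (2S,3S)-2-Lav-2-prenylbutane-1,3-diol
Conditions: LiAlH4, THF, 0 to 25 °C
Reagents that add atoms: none
Why: Hydride reduction of the ester to the neopentylic primary alcohol; no stereocentre is affected.

Step 6
Reactants: 8 (2S,3S)-2-Lav-2-prenylbutane-1,3-diol
Product: 9 (2S)-2-Lav-2-prenyl-3-oxobutanal
Conditions: Dess–Martin periodinane (2.5 equiv), CH2Cl2, 0 to 25 °C
Reagents that add atoms: none
Why: Dess–Martin oxidation of both hydroxyl groups, which deliberately destroys the carbinol centre that served as control element; the quaternary carbon has no α-hydrogen and cannot epimerise.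

Step 7
Reactants: 10 (4S)-4-benzyl-3-propanoyl-1,3-thiazolidine-2-thione; 11 acetaldehyde
Product: 12 (4S)-4-benzyl-3-[(2S,3R)-3-hydroxy-2-methylbutanoyl]-1,3-thiazolidine-2-thione
Conditions: TiCl4, i-Pr2NEt, N-methyl-2-pyrrolidinone, CH2Cl2, 0 °C; then 11, −78 to 0 °C
Reagents that add atoms: none
Why: Crimmins titanium-enolate aldol of an N-propanoyl thiazolidinethione under amine/NMP conditions that favour the non-chelated transition state, giving the Evans syn (2S,3R) adduct from the (S)-benzyl auxiliary; these two centres become the cis C2/C3 methyl pair.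

Step 8
Reactants: 12 (4S)-4-benzyl-3-[(2S,3R)-3-hydroxy-2-methylbutanoyl]-1,3-thiazolidine-2-thione; 13 potassium methyl malonate
Product: 15 methyl (4S,5R)-5-hydroxy-4-methyl-3-oxohexanoate, via acylmalonic acid half-ester 14 (not isolated)
Conditions: MgCl2, imidazole, THF, 25 °C; 1 M HCl work-up
Reagents that add atoms: none
Why: Decarboxylative Claisen condensation (Masamune–Brooks type) in which the magnesium enolate of the malonate half-ester displaces the activated thiazolidinethione amide directly, under conditions too mild to epimerise the α-methyl centre.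

Step 9
Reactants: 15 methyl (4S,5R)-5-hydroxy-4-methyl-3-oxohexanoate; 9 (2S)-2-Lav-2-prenyl-3-oxobutanal
Product: 17 methyl (5S,6R)-5,6-dimethyl-4-oxo-2-[(3S)-6-methyl-3-Lav-2-oxohept-5-en-3-yl]tetrahydro-2H-pyran-3-carboxylate (mixture at C2/C3), via Knoevenagel alkylidene keto ester 16 (not isolated)
Conditions: piperidine (20 mol %), AcOH (20 mol %), 4 Å molecular sieves, CH2Cl2, 25 °C
Reagents that add atoms: none
Why: Amine-catalysed Knoevenagel condensation at the aldehyde, then 6-endo-trig oxa-Michael closure of the δ-hydroxyl (Maitland–Japp-type tetrahydropyranone synthesis); Lewis acids are avoided because the aldehyde could undergo carbonyl-ene cyclisation with its olefins, and the two new ring centres become sp2 in step 10.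

Step 10
Reactants: 17 methyl (5S,6R)-5,6-dimethyl-4-oxo-2-[(3S)-6-methyl-3-Lav-2-oxohept-5-en-3-yl]tetrahydro-2H-pyran-3-carboxylate
Product: 20 methyl (2R,3S)-2,3-dimethyl-6-[(3S)-6-methyl-3-Lav-2-oxohept-5-en-3-yl]-4-oxo-3,4-dihydro-2H-pyran-5-carboxylate, via α-phenylselanyl keto ester 18 (not isolated), via selenoxide 19 (not isolated)
Conditions: NaH, THF, 0 °C; PhSeCl, −78 °C; then 30% H2O2, pyridine, CH2Cl2, 0 to 25 °C
Reagents that add atoms: none
Why: Reich-type α-selenenylation of the β-keto ester enolate anti to the bulky neighbouring substituent, then oxidation and selenoxide syn-elimination toward the only β-hydrogen (the ring CH–O, cis to selenium after anti attack), giving the vinylogous carbonate.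

Step 11
Reactants: 20 methyl (2R,3S)-2,3-dimethyl-6-[(3S)-6-methyl-3-Lav-2-oxohept-5-en-3-yl]-4-oxo-3,4-dihydro-2H-pyran-5-carboxylate
Product: 21 (2R,3S,8S)-5-hydroxy-2,3-dimethyl-8-Lav-8-prenyl-2,3-dihydro-4H-chromene-4,7(8H)-dione
Conditions: LiN(SiMe3)2 (2.5 equiv), THF, −78 to −20 °C; then 1 M HCl
Reagents that add atoms: none
Why: The kinetic lithium enolate forms at the acetyl methyl group (the other α-carbon is quaternary), adds to the carbomethoxy group and expels methoxide, and the vinylogous triketone is deprotonated at once by the second equivalent of base, which makes the sequence irreversible. This is a Dieckmann (intramolecular Claisen) condensation of a δ-keto ester to a cyclic 1,3-diketone, the bond construction by which polyketide chains close to phloroglucinol rings. The six-membered carbocycle (C4a, C5, C6, C7, C8, C8a) closes in a 6-(enolexo)-exo-trig mode onto an ester held on the preformed pyranone ring. No stereocentre is formed; C8 and the lavandulyl centre cannot epimerise, and C2/C3 should hold because deprotonation at the hindered tertiary C3 is slower than at the methyl group at −78 °C and the product is protected as its delocalised anion. The step needs C- over O-acylation (an enol lactone from O-attack would be reopened by methoxide, so the C-acyl anion is the thermodynamic sink) and attack at the ester rather than the C4 ketone (the aldol alternative would require a bridgehead enol ether). Fusion regiochemistry is not at issue because O1–C8a already exists.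

Step 12
Reactants: 21 (2R,3S,8S)-5-hydroxy-2,3-dimethyl-8-Lav-8-prenyl-2,3-dihydro-4H-chromene-4,7(8H)-dione; 22 (E)-cinnamaldehyde
Product: 23 (3S)-3-[(2R,3S,8S)-5-hydroxy-2,3-dimethyl-8-Lav-8-prenyl-4,7-dioxo-3,4,7,8-tetrahydro-2H-chromen-6-yl]-3-phenylpropanal (in equilibrium with its cyclic hemiacetals)
Conditions: (S)-α,α-diphenylprolinol trimethylsilyl ether (20 mol %), CH2Cl2, 0 to 25 °C
Reagents that add atoms: none
Why: Iminium-catalysed Michael addition (Jørgensen–Hayashi catalyst) of the cyclic vinylogous acid through C6, its only C–H nucleophilic position; the diphenyl(silyloxy)methyl group shields one face of the (E)-iminium ion, so the carbon nucleophile adds to the open face and the (S)-benzylic centre is set under catalyst control, C6 itself returning to sp2.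

Step 13
Reactants: 23 (3S)-3-[(2R,3S,8S)-5-hydroxy-2,3-dimethyl-8-Lav-8-prenyl-4,7-dioxo-3,4,7,8-tetrahydro-2H-chromen-6-yl]-3-phenylpropanal
Product: 24 (3S)-3-[(2R,3S,8S)-5-hydroxy-2,3-dimethyl-8-Lav-8-prenyl-4,7-dioxo-3,4,7,8-tetrahydro-2H-chromen-6-yl]-3-phenylpropanoic acid (target)
Conditions: NaClO2, NaH2PO4, 2-methyl-2-butene (excess), t-BuOH/H2O, 0 to 25 °C
Reagents that add atoms: sodium chlorite, [Na+].[O-]Cl=O
Why: Pinnick oxidation of the aldehyde, available from the hemiacetals by ring-chain tautomerism, with 2-methyl-2-butene scavenging hypochlorite to protect the olefins and the enol; no stereocentre is touched.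

Compound list
1 | (R)-lavandulol, (2R)-5-methyl-2-(prop-1-en-2-yl)hex-4-en-1-ol | C=C(C)[C@@H](CC=C(C)C)CO | starting material
2 | (R)-lavandulyl iodide, (2R)-1-iodo-5-methyl-2-(prop-1-en-2-yl)hex-4-ene | C=C(C)[C@@H](CC=C(C)C)CI | intermediate
3 | methyl acetoacetate | CC(=O)CC(=O)OC | starting material
4 | methyl 2-[(2S)-5-methyl-2-(prop-1-en-2-yl)hex-4-en-1-yl]-3-oxobutanoate, both C2 epimers | COC(=O)C(C[C@H](CC=C(C)C)C(C)=C)C(C)=O | intermediate
5 | methyl (3S)-3-hydroxy-2-[(2S)-5-methyl-2-(prop-1-en-2-yl)hex-4-en-1-yl]butanoate, both C2 epimers | COC(=O)C(C[C@H](CC=C(C)C)C(C)=C)[C@H](C)O | intermediate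
6 | prenyl bromide, 1-bromo-3-methylbut-2-ene | CC(C)=CCBr | starting material
7 | methyl (2R,3S)-3-hydroxy-2-[(2S)-5-methyl-2-(prop-1-en-2-yl)hex-4-en-1-yl]-2-(3-methylbut-2-en-1-yl)butanoate | COC(=O)[C@](CC=C(C)C)(C[C@H](CC=C(C)C)C(C)=C)[C@H](C)O | intermediate
8 | (2S,3S)-2-[(2S)-5-methyl-2-(prop-1-en-2-yl)hex-4-en-1-yl]-2-(3-methylbut-2-en-1-yl)butane-1,3-diol | OC[C@](CC=C(C)C)(C[C@H](CC=C(C)C)C(C)=C)[C@H](C)O | intermediate
9 | (2S)-2-[(2S)-5-methyl-2-(prop-1-en-2-yl)hex-4-en-1-yl]-2-(3-methylbut-2-en-1-yl)-3-oxobutanal | O=C[C@](CC=C(C)C)(C[C@H](CC=C(C)C)C(C)=C)C(C)=O | intermediate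
10 | (4S)-4-benzyl-3-propanoyl-1,3-thiazolidine-2-thione | CCC(=O)N1[C@@H](Cc2ccccc2)CSC1=S | starting material
11 | acetaldehyde | CC=O | starting material
12 | (4S)-4-benzyl-3-[(2S,3R)-3-hydroxy-2-methylbutanoyl]-1,3-thiazolidine-2-thione | C[C@@H](O)[C@H](C)C(=O)N1[C@@H](Cc2ccccc2)CSC1=S | intermediate
13 | potassium methyl malonate, potassium 3-methoxy-3-oxopropanoate | [K+].[O-]C(=O)CC(=O)OC | starting material
14 | (4S,5R)-5-hydroxy-2-(methoxycarbonyl)-4-methyl-3-oxohexanoic acid, mixture at C2 | C[C@@H](O)[C@H](C)C(=O)C(C(=O)O)C(=O)OC | intermediate (not isolated)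
15 | methyl (4S,5R)-5-hydroxy-4-methyl-3-oxohexanoate | C[C@@H](O)[C@H](C)C(=O)CC(=O)OC | intermediate
16 | methyl (4S,5R)-2-[(2S)-2-acetyl-5-methyl-2-Lav-hex-4-en-1-ylidene]-5-hydroxy-4-methyl-3-oxohexanoate, E/Z mixture | COC(=O)C(=C[C@](CC=C(C)C)(C[C@H](CC=C(C)C)C(C)=C)C(C)=O)C(=O)[C@@H](C)[C@@H](C)O | intermediate (not isolated)
17 | methyl (5S,6R)-5,6-dimethyl-4-oxo-2-[(3S)-6-methyl-3-Lav-2-oxohept-5-en-3-yl]tetrahydro-2H-pyran-3-carboxylate, mixture at C2/C3 | COC(=O)C1C(=O)[C@@H](C)[C@@H](C)OC1[C@](CC=C(C)C)(C[C@H](CC=C(C)C)C(C)=C)C(C)=O | intermediate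
18 | methyl (5S,6R)-5,6-dimethyl-4-oxo-3-(phenylselanyl)-2-[(3S)-6-methyl-3-Lav-2-oxohept-5-en-3-yl]tetrahydro-2H-pyran-3-carboxylate | COC(=O)C1([Se]c2ccccc2)C(=O)[C@@H](C)[C@@H](C)OC1[C@](CC=C(C)C)(C[C@H](CC=C(C)C)C(C)=C)C(C)=O | intermediate (not isolated)
19 | the Se-oxide of 18 (phenylseleninyl keto ester) | COC(=O)C1([Se](=O)c2ccccc2)C(=O)[C@@H](C)[C@@H](C)OC1[C@](CC=C(C)C)(C[C@H](CC=C(C)C)C(C)=C)C(C)=O | intermediate (not isolated)
20 | methyl (2R,3S)-2,3-dimethyl-6-[(3S)-6-methyl-3-Lav-2-oxohept-5-en-3-yl]-4-oxo-3,4-dihydro-2H-pyran-5-carboxylate | COC(=O)C1=C([C@](CC=C(C)C)(C[C@H](CC=C(C)C)C(C)=C)C(C)=O)O[C@H](C)[C@H](C)C1=O | intermediate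
21 | (2R,3S,8S)-5-hydroxy-2,3-dimethyl-8-[(2S)-5-methyl-2-(prop-1-en-2-yl)hex-4-en-1-yl]-8-(3-methylbut-2-en-1-yl)-2,3-dihydro-4H-chromene-4,7(8H)-dione | C=C(C)[C@@H](CC=C(C)C)C[C@]1(CC=C(C)C)C(=O)C=C(O)C2=C1O[C@H](C)[C@H](C)C2=O | intermediate
22 | (E)-cinnamaldehyde | O=C/C=C/c1ccccc1 | starting material
23 | (3S)-3-[(2R,3S,8S)-5-hydroxy-2,3-dimethyl-8-Lav-8-prenyl-4,7-dioxo-3,4,7,8-tetrahydro-2H-chromen-6-yl]-3-phenylpropanal | C=C(C)[C@@H](CC=C(C)C)C[C@]1(CC=C(C)C)C(=O)C([C@@H](CC=O)c2ccccc2)=C(O)C2=C1O[C@H](C)[C@H](C)C2=O | intermediate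
24 | (3S)-3-[(2R,3S,8S)-5-hydroxy-2,3-dimethyl-8-[(2S)-5-methyl-2-(prop-1-en-2-yl)hex-4-en-1-yl]-8-(3-methylbut-2-en-1-yl)-4,7-dioxo-3,4,7,8-tetrahydro-2H-chromen-6-yl]-3-phenylpropanoic acid | C=C(C)[C@@H](CC=C(C)C)C[C@]1(CC=C(C)C)C(=O)C([C@@H](CC(=O)O)c2ccccc2)=C(O)C2=C1O[C@H](C)[C@H](C)C2=O | target

Total step count: 13. Longest linear sequence: 11 steps (steps 1 to 6, then 9 to 13); steps 7 and 8 form the convergent branch.

Steps most likely to fail

Step 9. The condensation may be slow at the neopentylic aldehyde, the formyl group may be lost by retro-Claisen cleavage under the amine, or the oxa-Michael closure may stay incomplete. The fallback sets out from 9 and 12 and returns at 20, bypassing 15, 17 and step 10. Aldehyde 9 would be treated with the lithium enolate of methyl acetate (lithium diisopropylamide, THF, −78 °C), which should add to the formyl group much faster than to the hindered ketone, to give the β-hydroxy ester F1. Dess–Martin oxidation would give the β-keto ester F2. Soft enolisation (MgBr2·OEt2, i-Pr2NEt, CH2Cl2) and C-acylation by the acyl thiazolidinethione 12 would give the triacylmethane F3. Mild acid (pyridinium p-toluenesulfonate, toluene, 4 Å sieves, 50 °C) should then close the δ-hydroxyl onto the enolised hindered carbonyl with loss of water, giving 20.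

Step 10. The selenium electrophile or the benzeneselenenic acid set free may add to the three olefins, or the selenide may form as the diastereomer without a syn β-hydrogen. The fallback sets out from 17 and returns at 20. The sodium enolate of 17 (NaH, THF) would be silylated with Me3SiCl to the silyl enol ether F4. Saegusa–Ito oxidation (Pd(OAc)2, MeCN, 25 °C) would then pass through a palladium enolate that can reach either ring face and eliminates the ring C–H next to oxygen, giving 20.

Step 12. The hindered, strongly acidic nucleophile may react sluggishly with the iminium ion (catalyst protonation or enaminone formation), and reversible addition may erode facial selectivity. The fallback sets out from 21 and 22 and returns at 24, bypassing 23 and step 13. Under oxidative N-heterocyclic carbene catalysis (N-mesityl aminoindanol-derived chiral triazolium salt, enantiomer selected for the (S) centre, K2CO3, 3,3',5,5'-tetra-tert-butyldiphenoquinone, toluene), cinnamaldehyde becomes the α,β-unsaturated acyl azolium. Michael addition of C6 of 21 and acyl transfer to an enol oxygen should give the enol lactone F5 (the isomer closed on the C7 oxygen would serve equally). LiOH in aqueous THF at 0 °C would open the lactone to 24.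

Further compounds
F1 | step 9 | methyl (4S)-4-acetyl-3-hydroxy-7-methyl-4-[(2S)-5-methyl-2-(prop-1-en-2-yl)hex-4-en-1-yl]oct-6-enoate, mixture at C3 | COC(=O)CC(O)[C@](CC=C(C)C)(C[C@H](CC=C(C)C)C(C)=C)C(C)=O
F2 | step 9 | methyl (4R)-4-acetyl-7-methyl-4-[(2S)-5-methyl-2-(prop-1-en-2-yl)hex-4-en-1-yl]-3-oxooct-6-enoate | COC(=O)CC(=O)[C@](CC=C(C)C)(C[C@H](CC=C(C)C)C(C)=C)C(C)=O
F3 | step 9 | methyl (4R)-4-acetyl-2-[(2S,3R)-3-hydroxy-2-methylbutanoyl]-7-methyl-4-[(2S)-5-methyl-2-(prop-1-en-2-yl)hex-4-en-1-yl]-3-oxooct-6-enoate, mixture at C2 | COC(=O)C(C(=O)[C@@H](C)[C@@H](C)O)C(=O)[C@](CC=C(C)C)(C[C@H](CC=C(C)C)C(C)=C)C(C)=O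
F4 | step 10 | methyl (5S,6R)-5,6-dimethyl-2-[(3S)-6-methyl-3-Lav-2-oxohept-5-en-3-yl]-4-(trimethylsilyloxy)-5,6-dihydro-2H-pyran-3-carboxylate, mixture at C2 | COC(=O)C1=C(O[Si](C)(C)C)[C@@H](C)[C@@H](C)OC1[C@](CC=C(C)C)(C[C@H](CC=C(C)C)C(C)=C)C(C)=O
F5 | step 12 | enol lactone of 24 closed between the side-chain carboxyl and the C5 enol oxygen, (S) at the phenyl-bearing carbon | C=C(C)[C@@H](CC=C(C)C)C[C@]1(CC=C(C)C)C(=O)C3=C(OC(=O)C[C@H]3c4ccccc4)C2=C1O[C@H](C)[C@H](C)C2=O
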